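Atom labels: butenolide O1, C2(=O), C3, C4 (CH2OH), C5; side chain C6H2, C7H=C8(CH2OH), C9 onwards. Everything rests on cutting C8–C9 and C7–C6 together across the C7=C8 alkene. In one flask a homofarnesylcopper adds syn to propiolaldehyde diethyl acetal (C7, C8 and the masked hydroxymethyl carbon) and the alkenylcopper formed opens methyl (R)-glycidate (C4–C6). The step exploits that C8 holds C9 cis to C6, which is what syn addition across an alkyne delivers, and that the only stereocentre, C5, sits next to C6, where a chiral epoxide places it. The precursor is a plain primary bromide; the butenolide ring is closed afterwards.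

Key step: step 5

Remark: the 1-ethoxyethyl group carries an uncontrolled acetal stereocentre, so 9, 17, 18, 20 and 21 are mixtures of epimers at that carbon only; it is removed in step 9.

Step 1
Reactants: 1 (2E,6E)-farnesyl bromide; 2 (chloromethyl)(isopropoxy)dimethylsilane
Product: 4 isopropoxy(dimethyl)[(3E,7E)-4,8,12-trimethyltrideca-3,7,11-trien-1-yl]silane, via silylmethyl Grignard reagent 3 (not isolated)
Conditions: 2, Mg, THF, 40 °C; then 1, Li2CuCl4 (3 mol%), THF, −20 °C to rt
Reagents that add atoms: none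
Why: Copper-catalysed Grignard cross-coupling at the primary carbon of the allylic bromide (SN2) should keep the 2E geometry, and the silylmethyl Grignard reagent serves as a hydroxymethyl anion equivalent that supplies C9.

Step 2
Reactants: 4 isopropoxy(dimethyl)[(3E,7E)-4,8,12-trimethyltrideca-3,7,11-trien-1-yl]silane
Product: 5 (3E,7E)-4,8,12-trimethyltrideca-3,7,11-trien-1-ol (homofarnesol)
Conditions: 30% H2O2, KF, KHCO3, THF/MeOH, rt
Reagents that add atoms: hydrogen peroxide, OO
Why: Tamao oxidation converts the alkoxysilane C–Si bond into C–OH with basic peroxide, which should not epoxidise unactivated trisubstituted alkenes.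

Step 3
Reactants: 5 (3E,7E)-4,8,12-trimethyltrideca-3,7,11-trien-1-ol
Product: 6 (3E,7E)-1-bromo-4,8,12-trimethyltrideca-3,7,11-triene (homofarnesyl bromide)
Conditions: CBr4, PPh3, CH2Cl2, 0 °C
Reagents that add atoms: carbon tetrabromide, BrC(Br)(Br)Br
Why: Appel reaction, an SN2 displacement of the activated primary alcohol under neutral conditions that leave the alkenes untouched.

Step 4
Reactants: 7 (tributylstannyl)methanol; 8 ethyl vinyl ether
Product: 9 tributyl[(1-ethoxyethoxy)methyl]stannane
Conditions: PPTS (cat.), CH2Cl2, 0 °C to rt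
Reagents that add atoms: none
Why: Acid-catalysed addition of the alcohol to the enol ether (acetal formation) gives the tin precursor of a protected hydroxymethyl anion.

Step 5
Reactants: 6 (3E,7E)-homofarnesyl bromide; 10 3,3-diethoxyprop-1-yne; 11 methyl (R)-oxirane-2-carboxylate (methyl (R)-glycidate)
Product: 15 methyl (2R,4E,8E,12E)-5-(diethoxymethyl)-2-hydroxy-9,13,17-trimethyloctadeca-4,8,12,16-tetraenoate, via homofarnesylmagnesium bromide 12 (not isolated), via homofarnesylcopper 13 (not isolated), via alkenylcopper 14 (not isolated)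
Conditions: Mg, THF, 40 °C; CuBr·SMe2 (1 equiv), THF, −45 °C; 10, −45 to −25 °C; LiC≡C-n-Pr (from 1-pentyne, n-BuLi), DMPU, then 11, −25 to 0 °C; aq NH4Cl
Reagents that add atoms: none
Why: Alkylcopper 13 adds across the terminal alkyne of 10 in a concerted syn fashion (Normant carbocupration), the alkyl group going to the internal carbon C8 and copper to the terminal carbon C7, and after activation as a mixed alkynylcuprate the C7–Cu bond of 14 opens 11 by SN2 attack at the unsubstituted epoxide carbon (the future C6) with retention at the alkenyl carbon. The closest known reaction type is the carbocupration of 1-alkynes, propiolaldehyde acetals included, followed by capture of the alkenylcopper by an epoxide. No ring is closed. No stereocentre is created: C5 comes unchanged from 11 because its C–O bond is never broken, and the C7=C8 geometry (C9 cis to C6) follows from the syn addition and the configurational stability of 14 at low temperature. The step needs branched regioselectivity, which the normal polarity of 1-alkyne carbocupration should provide in THF where the acetal oxygens do not steer copper to C8, and chemoselectivity for the epoxide over the ester, which organocopper reagents show. With copper on C7 there is no β-alkoxy group for 14 to expel, so collapse to an allene is not open to it.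

Step 6
Reactants: 15 methyl (2R,4E,8E,12E)-5-(diethoxymethyl)-2-hydroxy-9,13,17-trimethyloctadeca-4,8,12,16-tetraenoate
Product: 16 (2R,4E,8E,12E)-5-(diethoxymethyl)-2-hydroxy-N-methoxy-N,9,13,17-tetramethyloctadeca-4,8,12,16-tetraenamide
Conditions: MeNH(OMe)·HCl, i-PrMgCl, THF, −20 to 0 °C
Reagents that add atoms: N,O-dimethylhydroxylamine hydrochloride, CNOC.Cl
Why: Weinreb amide formation by aminolysis of the methyl ester with the magnesium amide, where the C5 alkoxide formed first should suppress deprotonation at C5.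

Step 7
Reactants: 16 Weinreb amide; 9 tributyl[(1-ethoxyethoxy)methyl]stannane
Product: 18 (3R,5E,9E,13E)-6-(diethoxymethyl)-1-(1-ethoxyethoxy)-3-hydroxy-10,14,18-trimethylnonadeca-5,9,13,17-tetraen-2-one, via alkoxymethyllithium 17 (not isolated)
Conditions: 9, n-BuLi, THF, −78 °C; then 16, −78 to −40 °C; aq NH4Cl
Reagents that add atoms: none
Why: Tin–lithium exchange gives the α-alkoxymethyllithium, which adds once to the Weinreb amide (ketone synthesis through a chelated tetrahedral intermediate) after one equivalent has deprotonated the C5 hydroxyl.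

Step 8
Reactants: 18 hydroxy ketone; 19 ketenylidenetriphenylphosphorane (Bestmann ylide)
Product: 21 (5R)-5-[(2E,6E,10E)-3-(diethoxymethyl)-7,11,15-trimethylhexadeca-2,6,10,14-tetraen-1-yl]-4-[(1-ethoxyethoxy)methyl]furan-2(5H)-one, via acyl ylide 20 (not isolated)
Conditions: 19, toluene, 80 °C
Reagents that add atoms: none
Why: The C5 hydroxyl adds to the ketene unit of the ylide to give ester ylide 20, whose intramolecular Wittig reaction with the neighbouring ketone closes the butenolide (C3=C4) under neutral conditions that should leave C5 untouched.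

Step 9
Reactants: 21 protected butenolide
Product: 22 (2E,5E,9E)-2-{2-[(2R)-3-(hydroxymethyl)-5-oxo-2,5-dihydrofuran-2-yl]ethylidene}-6,10,14-trimethylpentadeca-5,9,13-trienal
Conditions: PPTS, acetone/H2O, 40 °C
Reagents that add atoms: water, O
Why: Acid-catalysed acetal hydrolysis removes the ethoxyethyl group and unmasks the enal in one operation, and the enal geometry set in step 5 is also the thermodynamically preferred one for a 2-alkyl-2-enal.

Step 10
Reactants: 22 enal
Product: 23 hippolide E, (5R)-4-(hydroxymethyl)-5-[(2E,6E,10E)-3-(hydroxymethyl)-7,11,15-trimethylhexadeca-2,6,10,14-tetraen-1-yl]furan-2(5H)-one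
Conditions: NaBH4, CeCl3·7H2O, MeOH, −78 °C
Reagents that add atoms: none
Why: Luche reduction delivers hydride 1,2 to the aldehyde much faster than to the butenolide, so only the formyl group on C8 should be reduced.

Compound list
1 | (2E,6E)-farnesyl bromide, (2E,6E)-1-bromo-3,7,11-trimethyldodeca-2,6,10-triene | CC(C)=CCC/C(C)=C/CC/C(C)=C/CBr | starting material
2 | (chloromethyl)(isopropoxy)dimethylsilane | CC(C)O[Si](C)(C)CCl | starting material
3 | [(isopropoxydimethylsilyl)methyl]magnesium chloride | CC(C)O[Si](C)(C)C[Mg]Cl | intermediate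
4 | isopropoxy(dimethyl)[(3E,7E)-4,8,12-trimethyltrideca-3,7,11-trien-1-yl]silane | CC(C)=CCC/C(C)=C/CC/C(C)=C/CC[Si](C)(C)OC(C)C | intermediate
5 | (3E,7E)-4,8,12-trimethyltrideca-3,7,11-trien-1-ol (homofarnesol) | CC(C)=CCC/C(C)=C/CC/C(C)=C/CCO | intermediate
6 | (3E,7E)-1-bromo-4,8,12-trimethyltrideca-3,7,11-triene (homofarnesyl bromide) | CC(C)=CCC/C(C)=C/CC/C(C)=C/CCBr | intermediate
7 | (tributylstannyl)methanol | CCCC[Sn](CCCC)(CCCC)CO | starting material
8 | ethyl vinyl ether | C=COCC | starting material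
9 | tributyl[(1-ethoxyethoxy)methyl]stannane | CCCC[Sn](CCCC)(CCCC)COC(C)OCC | intermediate
10 | 3,3-diethoxyprop-1-yne | C#CC(OCC)OCC | starting material
11 | methyl (R)-oxirane-2-carboxylate (methyl (R)-glycidate) | COC(=O)[C@H]1CO1 | starting material
12 | (3E,7E)-homofarnesylmagnesium bromide | CC(C)=CCC/C(C)=C/CC/C(C)=C/CC[Mg]Br | intermediate
13 | (3E,7E)-homofarnesylcopper(I), as its magnesium bromide complex | CC(C)=CCC/C(C)=C/CC/C(C)=C/CC[Cu] | intermediate
14 | [(1E,5E,9E)-2-(diethoxymethyl)-6,10,14-trimethylpentadeca-1,5,9,13-tetraen-1-yl]copper(I) | CC(C)=CCC/C(C)=C/CC/C(C)=C/CC/C(=C\[Cu])C(OCC)OCC | intermediate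
15 | methyl (2R,4E,8E,12E)-5-(diethoxymethyl)-2-hydroxy-9,13,17-trimethyloctadeca-4,8,12,16-tetraenoate | CC(C)=CCC/C(C)=C/CC/C(C)=C/CC/C(=C\C[C@@H](O)C(=O)OC)C(OCC)OCC | intermediate
16 | (2R,4E,8E,12E)-5-(diethoxymethyl)-2-hydroxy-N-methoxy-N,9,13,17-tetramethyloctadeca-4,8,12,16-tetraenamide | CC(C)=CCC/C(C)=C/CC/C(C)=C/CC/C(=C\C[C@@H](O)C(=O)N(C)OC)C(OCC)OCC | intermediate
17 | [(1-ethoxyethoxy)methyl]lithium | [Li]COC(C)OCC | intermediate
18 | (3R,5E,9E,13E)-6-(diethoxymethyl)-1-(1-ethoxyethoxy)-3-hydroxy-10,14,18-trimethylnonadeca-5,9,13,17-tetraen-2-one | CC(C)=CCC/C(C)=C/CC/C(C)=C/CC/C(=C\C[C@@H](O)C(=O)COC(C)OCC)C(OCC)OCC | intermediate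
19 | ketenylidenetriphenylphosphorane | O=C=C=P(c1ccccc1)(c1ccccc1)c1ccccc1 | starting material
20 | (3R,5E,9E,13E)-6-(diethoxymethyl)-1-(1-ethoxyethoxy)-10,14,18-trimethyl-2-oxononadeca-5,9,13,17-tetraen-3-yl (triphenylphosphoranylidene)acetate | CC(C)=CCC/C(C)=C/CC/C(C)=C/CC/C(=C\C[C@@H](OC(=O)C=P(c1ccccc1)(c1ccccc1)c1ccccc1)C(=O)COC(C)OCC)C(OCC)OCC | intermediate
21 | (5R)-5-[(2E,6E,10E)-3-(diethoxymethyl)-7,11,15-trimethylhexadeca-2,6,10,14-tetraen-1-yl]-4-[(1-ethoxyethoxy)methyl]furan-2(5H)-one | CC(C)=CCC/C(C)=C/CC/C(C)=C/CC/C(=C\C[C@H]1OC(=O)C=C1COC(C)OCC)C(OCC)OCC | intermediate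
22 | (2E,5E,9E)-2-{2-[(2R)-3-(hydroxymethyl)-5-oxo-2,5-dihydrofuran-2-yl]ethylidene}-6,10,14-trimethylpentadeca-5,9,13-trienal | CC(C)=CCC/C(C)=C/CC/C(C)=C/CC/C(=C\C[C@H]1OC(=O)C=C1CO)C=O | intermediate
23 | hippolide E, (5R)-4-(hydroxymethyl)-5-[(2E,6E,10E)-3-(hydroxymethyl)-7,11,15-trimethylhexadeca-2,6,10,14-tetraen-1-yl]furan-2(5H)-one | CC(C)=CCC/C(C)=C/CC/C(C)=C/CC/C(=C\C[C@H]1OC(=O)C=C1CO)CO | target

Total step count: 10. Longest linear sequence: 9 steps (steps 1–3 and 5–10); step 4 prepares a reagent on a side branch.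

Steps most likely to fail

Step 5. The copper–carbon addition may take the linear course, with copper at C8 and loss of ethoxide to an allene, or the hindered alkenylcopper may be protonated on work-up before it opens the epoxide. The fallback builds the alkene by cross-coupling on a preformed bromo enal; it sets out from 11 and 6 and comes back at 15. Copper-catalysed opening of 11 with vinylmagnesium bromide (CuI cat., THF, −40 °C) should give methyl (R)-2-hydroxypent-4-enoate F1. Cross-metathesis with acrolein (second-generation ruthenium catalyst, CH2Cl2, 40 °C) should give methyl (2R,4E)-2-hydroxy-6-oxohex-4-enoate F2. Bromine addition and elimination (Br2, CH2Cl2, −78 °C, then Et3N) should give methyl (2R,4Z)-5-bromo-2-hydroxy-6-oxohex-4-enoate F3, with bromine cis to C6. Bromide 6 is converted into (3E,7E)-homofarnesylzinc bromide F4 (Zn, LiCl, THF) and joined to F3 by Negishi coupling (Pd(OAc)2, SPhos, THF, rt), which replaces bromine with retention and should give methyl (2R,4E,8E,12E)-5-formyl-2-hydroxy-9,13,17-trimethyloctadeca-4,8,12,16-tetraenoate F5. Acetalisation (HC(OEt)3, EtOH, PPTS) returns to 15.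

Step 7. Addition of the organolithium to an amide that carries a lithium alkoxide may stall, and the ketol formed may shift its carbonyl group by enediol tautomerism or lose configuration at C5 during work-up. The fallback avoids the ketol and makes the C4–CH2OH bond by cross-coupling; it sets out from 15 and comes back at 22. Acetylation (Ac2O, pyridine, DMAP) should give methyl (2R,4E,8E,12E)-2-acetoxy-5-(diethoxymethyl)-9,13,17-trimethyloctadeca-4,8,12,16-tetraenoate F6. Dieckmann condensation (LiHMDS, THF, −78 to 0 °C) should give the tetronic acid (5R)-5-[(2E,6E,10E)-3-(diethoxymethyl)-7,11,15-trimethylhexadeca-2,6,10,14-tetraen-1-yl]-4-hydroxyfuran-2(5H)-one F7. Triflation (Tf2O, i-Pr2NEt, CH2Cl2, −78 °C) should give (2R)-2-[(2E,6E,10E)-3-(diethoxymethyl)-7,11,15-trimethylhexadeca-2,6,10,14-tetraen-1-yl]-5-oxo-2,5-dihydrofuran-3-yl trifluoromethanesulfonate F8. Stille coupling with (tributylstannyl)methanol 7 (Pd(PPh3)4, LiCl, dioxane, 90 °C) should give (5R)-5-[(2E,6E,10E)-3-(diethoxymethyl)-7,11,15-trimethylhexadeca-2,6,10,14-tetraen-1-yl]-4-(hydroxymethyl)furan-2(5H)-one F9. The conditions of step 9 then hydrolyse its diethyl acetal to 22.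

Step 8. The acylated ylide may fail to close onto the ketone at a temperature low enough to prevent enolisation towards C5, with loss of optical purity. The fallback makes the C5–O acyl bond first and then closes C3=C4 by an anionic phosphonate olefination at low temperature; it sets out from 18 and comes back at 21. Esterification with diethylphosphonoacetic acid (DIC, DMAP cat., CH2Cl2, 0 °C) should give (3R,5E,9E,13E)-6-(diethoxymethyl)-1-(1-ethoxyethoxy)-10,14,18-trimethyl-2-oxononadeca-5,9,13,17-tetraen-3-yl 2-(diethoxyphosphoryl)acetate F10. Intramolecular Horner–Wadsworth–Emmons reaction (LiCl, i-Pr2NEt, MeCN, 0 °C) then gives 21.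

Further compounds
F1 | step 5 | methyl (R)-2-hydroxypent-4-enoate | C=CC[C@@H](O)C(=O)OC
F2 | step 5 | methyl (2R,4E)-2-hydroxy-6-oxohex-4-enoate | O=C/C=C/C[C@@H](O)C(=O)OC
F3 | step 5 | methyl (2R,4Z)-5-bromo-2-hydroxy-6-oxohex-4-enoate | O=C/C(Br)=C/C[C@@H](O)C(=O)OC
F4 | step 5 | (3E,7E)-homofarnesylzinc bromide | CC(C)=CCC/C(C)=C/CC/C(C)=C/CC[Zn]Br
F5 | step 5 | methyl (2R,4E,8E,12E)-5-formyl-2-hydroxy-9,13,17-trimethyloctadeca-4,8,12,16-tetraenoate | CC(C)=CCC/C(C)=C/CC/C(C)=C/CC/C(=C\C[C@@H](O)C(=O)OC)C=O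
F6 | step 7 | methyl (2R,4E,8E,12E)-2-acetoxy-5-(diethoxymethyl)-9,13,17-trimethyloctadeca-4,8,12,16-tetraenoate | CC(C)=CCC/C(C)=C/CC/C(C)=C/CC/C(=C\C[C@@H](OC(C)=O)C(=O)OC)C(OCC)OCC
F7 | step 7 | (5R)-5-[(2E,6E,10E)-3-(diethoxymethyl)-7,11,15-trimethylhexadeca-2,6,10,14-tetraen-1-yl]-4-hydroxyfuran-2(5H)-one | CC(C)=CCC/C(C)=C/CC/C(C)=C/CC/C(=C\C[C@H]1OC(=O)C=C1O)C(OCC)OCC
F8 | step 7 | (2R)-2-[(2E,6E,10E)-3-(diethoxymethyl)-7,11,15-trimethylhexadeca-2,6,10,14-tetraen-1-yl]-5-oxo-2,5-dihydrofuran-3-yl trifluoromethanesulfonate | CC(C)=CCC/C(C)=C/CC/C(C)=C/CC/C(=C\C[C@H]1OC(=O)C=C1OS(=O)(=O)C(F)(F)F)C(OCC)OCC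
F9 | step 7 | (5R)-5-[(2E,6E,10E)-3-(diethoxymethyl)-7,11,15-trimethylhexadeca-2,6,10,14-tetraen-1-yl]-4-(hydroxymethyl)furan-2(5H)-one | CC(C)=CCC/C(C)=C/CC/C(C)=C/CC/C(=C\C[C@H]1OC(=O)C=C1CO)C(OCC)OCC
F10 | step 8 | (3R,5E,9E,13E)-6-(diethoxymethyl)-1-(1-ethoxyethoxy)-10,14,18-trimethyl-2-oxononadeca-5,9,13,17-tetraen-3-yl 2-(diethoxyphosphoryl)acetate | CC(C)=CCC/C(C)=C/CC/C(C)=C/CC/C(=C\C[C@@H](OC(=O)CP(=O)(OCC)OCC)C(=O)COC(C)OCC)C(OCC)OCC
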